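(The runs were generated by integration on assumed constants; noise was put on by code.)

The choice between the spring and the autumn recipe is a choice of how much free base to charge, so the first question is what that free base buys.

in all of them: electrophile 20 mM

|  | nucleophile | free base | remark | time |
|---|---|---|---|---|
| Thursday's | 20 mM | 8.5 mM | run made earlier |  |
| Friday's | 20 mM | 12 mM | run made earlier |  |
| spring | 20.0 mM | 10.0 mM |  | 3.0 d |
| autumn | 20.0 mM | 20.0 mM |  | 3.0 d |

- Thursday's (time / h: electrophile / %, target / %): 5.00: 38.9, 50.8; 12.0: 29.3, 43.7; 25.0: 25.4, 25.8; 40.0: 23.9, 14.1; 48.0: 23.0, 11.0
- Friday's (time / h: electrophile / %, target / %): 5.00: 33.8, 53.6; 12.0: 21.6, 47.9; 25.0: 18.1, 28.3; 40.0: 15.8, 15.7; 48.0: 15.4, 12.4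

(readings scatter by 0.5 percentage points)

1. part of the electrophile that has reacted at the end, spring
2. part of the electrophile that has reacted at the end, autumn
3. what raising the concentration of free base from its lowest to its highest value here does to the part of the electrophile that has reacted (changes below 5 percentage points count as none) (it rises / it falls / no change)



A first count takes each electrophile that reacts to use one nucleophile and set free one acid. In this count the free base takes up that acid; past that point the acid protonates nucleophile, and each further electrophile costs 2 nucleophile, which makes the nucleophile the limiting reagent. This counting folds the charges into one number, the ceiling. For spring it is 75.0 %: the sum of nucleophile and free base charged, over 2 times the electrophile charged, which is the share of the electrophile that this count lets react while free nucleophile lasts.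

The ceiling of Thursday's run is 71.2 % and its reading at 48.0 h is 77.0 %; Friday's ceiling is 80.0 % and its reading is 84.6 %. So one number places the stall, but the readings stand on average 5.2 percentage points above it and are still creeping. Carrying that creep from 25.0 h–48.0 h on to 3.0 d adds 2.7 points, so my reckoning for spring is 82.8 %.

Autumn's ceiling is 100 %, so there the number stops speaking and time takes over. Friday's first reading gives a halving time of 2.55 h. With equal charges the share left is that time over itself plus the time elapsed, so autumn reaches 96.6 %, a rise of 14 points over spring.

The forecast stands lower for spring at 81.5 %, gives 97 % for autumn and says it rises, holding of autumn that “base is stoichiometric, so no stall”.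

    target ⇌ isomer of the product (K = 26.5, k = 0.0471 h⁻¹)
    electrophile + nucleophile → acid set free + target (k = 19.0 L mol⁻¹ h⁻¹)
    electrophile + target → side product (k = 0.327 L mol⁻¹ h⁻¹)
    nucleophile + acid set free ⇌ protonated nucleophile, settled at all times (K = 23000 L mol⁻¹)
    acid set free + free base ⇌ salt of the base, settled at all times (K = 3.10 × 10⁶ L mol⁻¹)

The flask gives 81.7 % for spring, 6.7 points above its ceiling of 75.0 %, and 97.2 % for autumn, so it rises, by 16 points. At the end of spring, free nucleophile stands at 0.547 % of its charge, with 4.13 mM of protonated nucleophile beside it. The spring recipe with 80 mM of electrophile has a ceiling of 18.8 %; that flask reaches 29.4 %, and side product holds 13.7 % of its electrophile.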